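**Retrosynthetic overview**

1. Feature: the only ring is a 4-methoxycyclohex-2-en-1-one, numbered C1 (C=O), C2=C3, C4 (OMe), C5 (CH2), C6 (quaternary, carrying allyl and side-chain carbon C7), with C8 the carbinol carbon. C1–C4 carry the oxygen pattern of a 1,1,4-trioxygenated butadiene, and C5–C6 that of a 2-allyl vinyl ketone whose carbonyl carbon is C7.
2. 22 ⇐ 21 (C1 as dimethyl ketal) ⇐ aryl ketone 20, where C7 and C8 are set together by a dynamic carbonyl hydrogenation; 20 ⇐ aldehyde 16 + aryl Grignard reagent 18, then oxidation.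
3. 16 ⇐ methyl ketone 14 by one-carbon homologation (sulfur ylide epoxidation, hydride-shift rearrangement).
4. 14 ⇐ diene 6 + enone 12 by a catalytic enantioselective Diels–Alder reaction that forms C4–C5 and C1–C6 and closes the only ring.
5. 6 ⇐ (Z)-enoate 4 ⇐ ynoate 3 ⇐ 1; 12 ⇐ allylated acetoacetate 9 ⇐ 7 + 8.

Key step: step 6

Remark 1: Felkin–Anh addition of an aryl Grignard reagent to the (7S)-aldehyde would give the 8R carbinol (hydroxyl syn to the C7 methyl), whereas the target is 8S (anti); C8 is therefore set by hydride delivery to the aryl ketone, which gives the anti isomer under the same model.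

Remark 2: C6 carries two sterically similar methylene arms and cannot be expected to bias C7; C7 is therefore left uncontrolled until the enolisable aryl ketone 20 and is set there together with C8.

Remark 3: γ-deprotonation of an (E)-4-alkoxy-2-enoate is expected to give the (3Z)-dienolate, a poor Diels–Alder diene; the diene is therefore made from the (Z)-enoate, which should give the (3E)-dienolate. The C1 geometry of the diene is of no consequence because C1 ends as a ketal carbon with two methoxy groups.

Remark 4: the face selection of the oxazaborolidinium cation for an α-alkyl vinyl ketone is assumed to follow that of other coordinated enones; the (S)-catalyst is written, and its antipode is taken if the first run shows the opposite sense.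

**Route**

Step 1
Reactants: 1 3-methoxyprop-1-yne
Product: 3 methyl 4-methoxybut-2-ynoate, via lithium acetylide 2 (not isolated)
Conditions: n-BuLi, THF, −78 °C; ClCO2Me, −78 → 0 °C
Reagents that add atoms: methyl chloroformate, COC(=O)Cl
Why: Deprotonation of the terminal alkyne and C-acylation of the lithium acetylide with a chloroformate is the standard alkynoate synthesis, and the propargylic ether is inert at low temperature.

Step 2
Reactants: 3 methyl 4-methoxybut-2-ynoate
Product: 4 methyl (2Z)-4-methoxybut-2-enoate
Conditions: H2 (1 atm), Pd/CaCO3 poisoned with Pb(OAc)2, quinoline, EtOAc, rt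
Reagents that add atoms: none
Why: Lindlar semihydrogenation adds hydrogen syn to the alkyne and should stop at the (Z)-enoate, the geometry required for step 3.

Step 3
Reactants: 4 methyl (2Z)-4-methoxybut-2-enoate
Product: 6 (1Z,3E)-1,4-dimethoxy-1-(trimethylsilyloxy)buta-1,3-diene, via lithium dienolate 5 (not isolated)
Conditions: LiN(i-Pr)2, DMPU, THF, −78 °C; Me3SiCl, −78 °C → rt; distil
Reagents that add atoms: chlorotrimethylsilane, C[Si](C)(C)Cl
Why: Carbonyl-directed γ-deprotonation of a (Z)-enoate gives the s-cis dienolate, in which the C4 methoxy group must point outward, so O-silylation (silyl dienolate formation) should give the (3E)-vinylketene acetal.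

Step 4
Reactants: 7 ethyl acetoacetate; 8 allyl bromide
Product: 9 ethyl 2-acetylpent-4-enoate (racemic)
Conditions: NaOEt, EtOH, reflux
Reagents that add atoms: none
Why: Acetoacetic ester alkylation, C-allylation of the stabilised sodium enolate by SN2 displacement of bromide.

Step 5
Reactants: 9 ethyl 2-acetylpent-4-enoate
Product: 12 3-methylidenehex-5-en-2-one, via keto acid 10 (not isolated), via Mannich acid 11 (not isolated)
Conditions: KOH, H2O, rt; HCl to pH 5, 0 °C; Et2NH, 37% aq CH2O, 0 °C → rt; distil from hydroquinone, use fresh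
Reagents that add atoms: formaldehyde, C=O
Why: Decarboxylative Mannich methylenation: the β-keto acid adds to the diethyl(methylene)iminium ion at its doubly activated carbon and the adduct loses CO2 and Et2NH, so the methylene group can only appear on the carbon that carried the carboxyl group.

Step 6
Reactants: 6 (1Z,3E)-1,4-dimethoxy-1-(trimethylsilyloxy)buta-1,3-diene; 12 3-methylidenehex-5-en-2-one
Product: 14 1-[(1R,5R)-2,2,5-trimethoxy-1-(prop-2-en-1-yl)cyclohex-3-en-1-yl]ethan-1-one, via mixed silyl ketal 13 (not isolated)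
Conditions: (S)-3,3-diphenyl-1-(2-methylphenyl)tetrahydro-1H,3H-pyrrolo[1,2-c][1,3,2]oxazaborole + HNTf2 (20 mol% each), Ph3PO (20 mol%), CH2Cl2, −78 °C, slow addition of 6; then MeOSiMe3, Me3SiOTf (10 mol%), −78 °C; pyridine
Reagents that add atoms: methoxytrimethylsilane, CO[Si](C)(C)C
Why: Proposed new method: binding of the oxazaborolidinium boron to the acetyl oxygen of 12 lowers the enone LUMO so that the vinylketene acetal adds in an asynchronous (4+2) cycloaddition, C4 (the terminus remote from the two C1 oxygens, highest HOMO coefficient) bonding to the methylene carbon C5 ahead of C1 bonding to C6; the closest known reactions are the oxazaborolidinium-catalysed Diels–Alder additions of silyloxy dienes to enones and 2-substituted enals and the Mukaiyama–Michael additions of silyl ketene acetals to enones under the same cations, but a 1,1,4-trioxygenated diene building an acyl-bearing quaternary carbon has not been shown. The six-membered ring closes by suprafacial–suprafacial cycloaddition, both bonds forming on one face of each partner, and in the stepwise limit the same ring would close by 6-(enolexo)-exo-trig attack of the C6 boron enolate on the C1 silyloxycarbenium ion. C6 is set by the catalyst, which blocks one face of the coordinated enone, and C4 is set relative to C6 by the (3E) geometry of 6 together with the acetyl-endo transition state, which brings the outward C4 methoxy group cis to C7. The step needs regio-, endo- and enantioselectivity: two oxygens on C1 against one on C4 fix the orientation, the Lewis-acid-bound carbonyl group takes the endo position in preference to the allyl CH2, and Ph3PO traps Me3Si+ so that no achiral silyl Lewis acid carries a background reaction. C6 is quaternary, so the adduct cannot aromatise and C2=C3, the C4 ether and the C1 ketal oxidation level arrive intact. Exchange of the silyloxy group of 13 for methoxy with MeOSiMe3 and catalytic Me3SiOTf (ionisation to the methoxycarbenium ion and capture by the silyl ether) then gives the dimethyl ketal 14, which masks C1 for the following steps.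

Step 7
Reactants: 14 1-[(1R,5R)-2,2,5-trimethoxy-1-(prop-2-en-1-yl)cyclohex-3-en-1-yl]ethan-1-one
Product: 15 2-methyl-2-[(1R,5R)-2,2,5-trimethoxy-1-(prop-2-en-1-yl)cyclohex-3-en-1-yl]oxirane (both epimers at the oxirane carbon)
Conditions: Me3S+ I−, n-BuLi, THF, −10 °C → rt
Reagents that add atoms: trimethylsulfonium iodide, C[S+](C)C.[I-]
Why: Corey–Chaykovsky methylene transfer from dimethylsulfonium methylide to the only free carbonyl group (C1 is a ketal and the ring alkene is no longer an acceptor) should give the terminal epoxide, whose new centre need not be controlled because C7 is reset at ketone 20.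

Step 8
Reactants: 15 2-methyl-2-[(1R,5R)-2,2,5-trimethoxy-1-(prop-2-en-1-yl)cyclohex-3-en-1-yl]oxirane
Product: 16 2-[(1R,5R)-2,2,5-trimethoxy-1-(prop-2-en-1-yl)cyclohex-3-en-1-yl]propanal (both C7 epimers)
Conditions: MeAl(OAr)2, Ar = 4-bromo-2,6-di-tert-butylphenyl (20 mol%), CH2Cl2, −78 °C
Reagents that add atoms: none
Why: Meinwald rearrangement: the bulky aluminium Lewis acid opens the epoxide at its tertiary carbon and a hydride shifts from the CH2O carbon, assisted by the oxygen lone pair, to give the aldehyde, while the size of the reagent should keep it off the hindered ketal oxygens.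

Step 9
Reactants: 16 2-[(1R,5R)-2,2,5-trimethoxy-1-(prop-2-en-1-yl)cyclohex-3-en-1-yl]propanal; 17 5-bromo-1,2,3-trimethoxybenzene
Product: 19 2-[(1R,5R)-2,2,5-trimethoxy-1-(prop-2-en-1-yl)cyclohex-3-en-1-yl]-1-(3,4,5-trimethoxyphenyl)propan-1-ol (mixture at C7 and C8), via aryl Grignard reagent 18 (not isolated)
Conditions: 17, Mg, THF, reflux; then 16, THF, −78 → 0 °C; quench H2O
Reagents that add atoms: none
Why: Grignard addition of the arylmagnesium bromide to the aldehyde forms the C8–aryl bond, and no selectivity is sought because both new centres are corrected through the ketone.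

Step 10
Reactants: 19 2-[(1R,5R)-2,2,5-trimethoxy-1-(prop-2-en-1-yl)cyclohex-3-en-1-yl]-1-(3,4,5-trimethoxyphenyl)propan-1-ol
Product: 20 2-[(1R,5R)-2,2,5-trimethoxy-1-(prop-2-en-1-yl)cyclohex-3-en-1-yl]-1-(3,4,5-trimethoxyphenyl)propan-1-one (both C7 epimers)
Conditions: (n-Pr4N)RuO4 (5 mol%), N-methylmorpholine N-oxide, 4 Å MS, CH2Cl2, rt
Reagents that add atoms: none
Why: Ley–Griffith oxidation of the benzylic alcohol under neutral conditions should leave the ketal and the alkenes untouched and merges the four alcohols into the C7-epimeric aryl ketone, in which C7–H is enolisable.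

Step 11
Reactants: 20 2-[(1R,5R)-2,2,5-trimethoxy-1-(prop-2-en-1-yl)cyclohex-3-en-1-yl]-1-(3,4,5-trimethoxyphenyl)propan-1-one
Product: 21 (1S,2S)-2-[(1R,5R)-2,2,5-trimethoxy-1-(prop-2-en-1-yl)cyclohex-3-en-1-yl]-1-(3,4,5-trimethoxyphenyl)propan-1-ol
Conditions: H2 (20 atm), trans-RuCl2[(R)-xylbinap][(R)-daipen] (2 mol%), t-BuOK (0.5 equiv), i-PrOH, 30 °C
Reagents that add atoms: none
Why: Noyori asymmetric hydrogenation with dynamic kinetic resolution: t-BuOK interconverts the C7 epimers through the enolate, the catalyst enantiomer that gives (S)-1-arylalkanols fixes C8, and only for the (7S)-ketone does this coincide with Felkin–Anh hydride attack anti to the quaternary C6, so the matched epimer should be drained to the anti (7S,8S)-alcohol, with the carbonyl-selective catalyst leaving the alkenes alone.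

Step 12
Reactants: 21 (1S,2S)-2-[(1R,5R)-2,2,5-trimethoxy-1-(prop-2-en-1-yl)cyclohex-3-en-1-yl]-1-(3,4,5-trimethoxyphenyl)propan-1-ol
Product: 22 (4R,6R)-6-[(1S,2S)-1-hydroxy-1-(3,4,5-trimethoxyphenyl)propan-2-yl]-4-methoxy-6-(prop-2-en-1-yl)cyclohex-2-en-1-one
Conditions: PPTS, acetone/H2O (9:1), rt
Reagents that add atoms: water, O
Why: Mild acid hydrolysis of the allylic dimethyl ketal through its conjugated oxocarbenium ion should release the enone without disturbing the benzylic alcohol, the C4 methyl ether or any of the four stereocentres, none of which is epimerisable under these conditions.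

**Compound list**

1 | 3-methoxyprop-1-yne (methyl propargyl ether) | C#CCOC | starting material
2 | lithium 3-methoxyprop-1-yn-1-ide | [Li+].[C-]#CCOC | intermediate (not isolated)
3 | methyl 4-methoxybut-2-ynoate | COCC#CC(=O)OC | intermediate
4 | methyl (2Z)-4-methoxybut-2-enoate | COC/C=C\C(=O)OC | intermediate
5 | lithium (1E,3E)-1,4-dimethoxybuta-1,3-dien-1-olate (O–Li cis to C3) | CO/C=C/C=C(/OC)[O-].[Li+] | intermediate (not isolated)
6 | (1Z,3E)-1,4-dimethoxy-1-(trimethylsilyloxy)buta-1,3-diene | CO/C=C/C=C(/OC)O[Si](C)(C)C | intermediate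
7 | ethyl acetoacetate | CCOC(=O)CC(C)=O | starting material
8 | allyl bromide | C=CCBr | starting material
9 | ethyl 2-acetylpent-4-enoate (racemic) | C=CCC(C(C)=O)C(=O)OCC | intermediate
10 | 2-acetylpent-4-enoic acid | C=CCC(C(C)=O)C(=O)O | intermediate (not isolated)
11 | 2-acetyl-2-[(diethylamino)methyl]pent-4-enoic acid | C=CCC(CN(CC)CC)(C(C)=O)C(=O)O | intermediate (not isolated)
12 | 3-methylidenehex-5-en-2-one | CC(=O)C(=C)CC=C | intermediate
13 | 1-[(1R,2S,5R)-2,5-dimethoxy-1-(prop-2-en-1-yl)-2-(trimethylsilyloxy)cyclohex-3-en-1-yl]ethan-1-one | C=CC[C@]1(C(C)=O)C[C@@H](OC)C=C[C@]1(OC)O[Si](C)(C)C | intermediate (not isolated)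
14 | 1-[(1R,5R)-2,2,5-trimethoxy-1-(prop-2-en-1-yl)cyclohex-3-en-1-yl]ethan-1-one | C=CC[C@]1(C(C)=O)C[C@@H](OC)C=CC1(OC)OC | intermediate
15 | 2-methyl-2-[(1R,5R)-2,2,5-trimethoxy-1-(prop-2-en-1-yl)cyclohex-3-en-1-yl]oxirane, both epimers at the oxirane carbon | C=CC[C@]1(C2(C)CO2)C[C@@H](OC)C=CC1(OC)OC | intermediate
16 | 2-[(1R,5R)-2,2,5-trimethoxy-1-(prop-2-en-1-yl)cyclohex-3-en-1-yl]propanal, both C7 epimers | C=CC[C@]1(C(C)C=O)C[C@@H](OC)C=CC1(OC)OC | intermediate
17 | 5-bromo-1,2,3-trimethoxybenzene | COc1cc(Br)cc(OC)c1OC | starting material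
18 | (3,4,5-trimethoxyphenyl)magnesium bromide | COc1cc([Mg]Br)cc(OC)c1OC | intermediate (not isolated)
19 | 2-[(1R,5R)-2,2,5-trimethoxy-1-(prop-2-en-1-yl)cyclohex-3-en-1-yl]-1-(3,4,5-trimethoxyphenyl)propan-1-ol, mixture at C7 and C8 | C=CC[C@]1(C(C)C(O)c2cc(OC)c(OC)c(OC)c2)C[C@@H](OC)C=CC1(OC)OC | intermediate
20 | 2-[(1R,5R)-2,2,5-trimethoxy-1-(prop-2-en-1-yl)cyclohex-3-en-1-yl]-1-(3,4,5-trimethoxyphenyl)propan-1-one, both C7 epimers | C=CC[C@]1(C(C)C(=O)c2cc(OC)c(OC)c(OC)c2)C[C@@H](OC)C=CC1(OC)OC | intermediate
21 | (1S,2S)-2-[(1R,5R)-2,2,5-trimethoxy-1-(prop-2-en-1-yl)cyclohex-3-en-1-yl]-1-(3,4,5-trimethoxyphenyl)propan-1-ol | C=CC[C@]1([C@H](C)[C@H](O)c2cc(OC)c(OC)c(OC)c2)C[C@@H](OC)C=CC1(OC)OC | intermediate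
22 | (4R,6R)-6-[(1S,2S)-1-hydroxy-1-(3,4,5-trimethoxyphenyl)propan-2-yl]-4-methoxy-6-(prop-2-en-1-yl)cyclohex-2-en-1-one | C=CC[C@]1([C@H](C)[C@H](O)c2cc(OC)c(OC)c(OC)c2)C[C@@H](OC)C=CC1=O | target

**Step count**

Total: 12 steps. Longest linear sequence: 10 steps (steps 1–3 and 6–12).

**Steps most likely to fail**

Step 6 (proposed new method). Silyl transfer from the diene to the triflimide counter-ion may release an achiral silyl Lewis acid that carries a racemic background reaction; the sequence may stop after the first C–C bond without ring closure; or exo approach may erode the C4/C6 relationship. The fallback gives up asymmetric catalysis. It sets out from 6 and 12, which are heated without any acid (toluene, 80–100 °C, sealed tube, radical inhibitor) in a thermal concerted Diels–Alder reaction of the kind known for vinylketene silyl acetals, to give the racemic mixed silyl ketal F1. The same MeOSiMe3/Me3SiOTf exchange gives the racemic ketal ketone F2, which is resolved by preparative chromatography on a chiral stationary phase (cellulose tris(3,5-dimethylphenylcarbamate)). The (1R,5R)-enantiomer is 14, where the route is rejoined; the (1S,5S)-enantiomer F3 is set aside.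

Step 8. The Lewis acid may ionise the allylic ketal, or a carbon substituent of C6 may migrate in place of hydride. The fallback avoids the Lewis acid and sets out from 15. Diethylaluminium 2,2,6,6-tetramethylpiperidide, Et2Al(tmp) (toluene, 0 °C), removes a methyl proton and opens the epoxide to the allylic alcohol F4. MnO2 (CH2Cl2, rt) oxidises it to the 2-substituted propenal F5. Conjugate reduction with the copper hydride [(Ph3P)CuH]6 (THF, rt, aqueous work-up) should then give aldehyde 16 as its C7 epimers, where the route is rejoined.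

Step 11. Enolisation at the hindered C7 may be too slow for the epimers to interconvert during hydrogenation, or hydrogen transfer to the hindered carbonyl group may be too slow. The fallback replaces the dynamic process by separation and substrate control and sets out from 20. The epimers are separated by chromatography into the (2S)-ketone F6 and the (2R)-ketone F7. F7 is re-equilibrated with DBU (toluene, 60 °C) to 20 and recycled. F6 is reduced with LiAlH4 (THF, −78 °C), where Felkin–Anh attack anti to the quaternary C6 should give 21, at which the route is rejoined.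

**Further compounds**

F1 | step 6 | racemic 1-[(1R*,2S*,5R*)-2,5-dimethoxy-1-(prop-2-en-1-yl)-2-(trimethylsilyloxy)cyclohex-3-en-1-yl]ethan-1-one | C=CC[C@]1(C(C)=O)C[C@@H](OC)C=C[C@]1(OC)O[Si](C)(C)C.C=CC[C@@]1(C(C)=O)C[C@H](OC)C=C[C@@]1(OC)O[Si](C)(C)C
F2 | step 6 | racemic 1-[(1R*,5R*)-2,2,5-trimethoxy-1-(prop-2-en-1-yl)cyclohex-3-en-1-yl]ethan-1-one | C=CC[C@]1(C(C)=O)C[C@@H](OC)C=CC1(OC)OC.C=CC[C@@]1(C(C)=O)C[C@H](OC)C=CC1(OC)OC
F3 | step 6 | 1-[(1S,5S)-2,2,5-trimethoxy-1-(prop-2-en-1-yl)cyclohex-3-en-1-yl]ethan-1-one | C=CC[C@@]1(C(C)=O)C[C@H](OC)C=CC1(OC)OC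
F4 | step 8 | 2-[(1R,5R)-2,2,5-trimethoxy-1-(prop-2-en-1-yl)cyclohex-3-en-1-yl]prop-2-en-1-ol | C=CC[C@]1(C(=C)CO)C[C@@H](OC)C=CC1(OC)OC
F5 | step 8 | 2-[(1R,5R)-2,2,5-trimethoxy-1-(prop-2-en-1-yl)cyclohex-3-en-1-yl]prop-2-enal | C=CC[C@]1(C(=C)C=O)C[C@@H](OC)C=CC1(OC)OC
F6 | step 11 | (2S)-2-[(1R,5R)-2,2,5-trimethoxy-1-(prop-2-en-1-yl)cyclohex-3-en-1-yl]-1-(3,4,5-trimethoxyphenyl)propan-1-one | C=CC[C@]1([C@H](C)C(=O)c2cc(OC)c(OC)c(OC)c2)C[C@@H](OC)C=CC1(OC)OC
F7 | step 11 | (2R)-2-[(1R,5R)-2,2,5-trimethoxy-1-(prop-2-en-1-yl)cyclohex-3-en-1-yl]-1-(3,4,5-trimethoxyphenyl)propan-1-one | C=CC[C@]1([C@@H](C)C(=O)c2cc(OC)c(OC)c(OC)c2)C[C@@H](OC)C=CC1(OC)OC
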